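The earlier runs and the new flask are simulated for an exercise.

The target in the oak flask read 28.2% at 20.0 min and 26.2% at 50.0 min, so it had stopped rising, and I wanted to know what had stopped it.

| flask | substrate | reagent | temperature | remark | time |
|---|---|---|---|---|---|
| oak | 0.70 M | 0.70 M | 70 °C | the very flask that is asked about, followed so far |  |
| flask | 0.70 M | 0.700 M | 70 °C |  | 1.0 h |

- oak (time / min: target / %, substrate / %): 2.50: 8.1, 88.2; 8.00: 19.8, 71.3; 15.0: 24.6, 63.2; 20.0: 28.2, 60.9; 30.0: 27.2, 55.9; 40.0: 28.1, 56.2; 50.0: 26.2, 57.6

(scatter of a reading: 1 percentage point)

- removed target is counted in
- the numbers in the tables scatter with a standard deviation of 1 percentage point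
- the earlier runs do not show what temperature does; that part of a forecast is a guess
- additions bring no volume worth counting
- a reading of substrate is of its free form alone

- Tuesday's: at 1.0 h raise the temperature by 15 K, then wait 30 min
- Saturday's: at 1.0 h take out 90% of the target then present, then wait 30 min
- Sunday's: at 1.0 h add reagent, 50.0% of the amount charged, then wait 30 min
- Friday's: change nothing and wait 30 min more

- target, in percent of the substrate first charged, at 1.0 h
- what to do for the largest gain in target; "none" if nothing gains more than 2 percentage points (Tuesday's / Saturday's / Sunday's / Friday's / none)
- target present, with what was taken out counted in, in percent of the substrate first charged, after Saturday's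
- target present, with what was taken out counted in, in percent of the substrate first charged, after Friday's

The readings show substrate and target but not the reagent, so I wrote the reagent's balance. Both were charged equally, so neither is the limiting reagent by charge. I assumed that each substrate used takes one reagent. With substrate at 56.2% at 40.0 min, the balance gives 56.2%. I call this the reagent ceiling: the share of the reagent charge that the substrate's use leaves over, and so the most that can still be free. Read at face value, it says that substrate did not use up the reagent, so the oak flask looked like a stopped equilibrium.

But one number was not enough, because a ceiling does not say how far below it the free reagent stood. If it stood at the ceiling, taking out target should pull more through. If it stood well below, substrate had fewer partners and the refill should be smaller. Sunday's adds 0.350 M of reagent in either case. I reckoned no gain for either option, so my choice of Sunday's was a judgement and did not follow from the ceiling.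

The forecast judged “so the flask looks equilibrated” and gave 27.5% now, 42% after Saturday's and 27.5% after Friday's. It chose Saturday's, and there I differed from it.

The flask gave 25.0% at 1.0 h, 27.6% after Saturday's and 21.8% after Friday's, and Sunday's gained most, 7 percentage points against 2.7 points for Saturday's.

    substrate + reagent ⇌ target (K = 5.70 /M, k = 0.00100 /M/s, Ea = 87.0 kJ/mol, ΔH = −67.0 kJ/mol)
    substrate + reagent ⇌ isomer of the product A (K = 4.10 /M, k = 4.50 × 10⁻⁴ /M/s, Ea = 78.0 kJ/mol, ΔH = −26.0 kJ/mol)
    reagent ⇌ dormant form (K = 13.0, k = 6.60 × 10⁻⁴ /s, Ea = 90.0 kJ/mol, ΔH = −45.0 kJ/mol)
    target ⇌ isomer of the product B (K = 0.480, k = 3.40 × 10⁻⁵ /s, Ea = 99.0 kJ/mol, ΔH = −76.0 kJ/mol)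
    (constants at 70 °C)

At 1.00 h free reagent stood at 7.7%, less than the ceiling of 56.2% read at 40.0 min, while the dormant form held 0.352 M, or 50.3% of the reagent charge. In a neighbouring flask charged with 2.8 M of reagent, substrate at 17.2% gives a ceiling of 79.3%. There free reagent stood at 11.7%, the dormant form held 1.89 M, and the target reached 48.7%.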